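**Retrosynthetic overview**

1. Ring B (the quinone ring) is the last ring formed: target 23 ⇐ (NH4)2Ce(NO3)6 oxidation of 1-ethoxy-4-methoxynaphthalene 22 ⇐ one-operation [4+2] benzannulation of ynol ether 18 with 1-methoxy-1-phenylpropan-2-one 20, which makes the C2–C3 bond and the C1–C8a bond of ring B.
2. Enabling feature: in ring B the C1(=O)–C2(alkyl) pair is a masked ketene (ynol ether: nucleophilic C2, ketenium-electrophilic C1), C3(Me)–C4(=O) is an α-oxygenated methyl ketone whose carbonyl carbon is C3, and benzo carbon C8a is an ortho CH of a phenyl ring placed for six-membered closure onto C1.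
3. 18 ⇐ lithium ethoxyacetylide + iodide 17 ⇐ alcohol 16 ⇐ silyl ether 15 ⇐ one iridium-catalysed asymmetric hydrogenation of hexaene 14, which sets all four methyl-bearing stereocentres.
4. 14 ⇐ Wittig union (C13'=C14') of the farnesol-derived C13 phosphonium salt 5 with cyclopentane aldehyde 12.
5. 12 ⇐ purchased cis-cyclopentane half-ester 6 (carries both ring stereocentres) via alkyne 9 and carboalumination/prenylation; the benzene and cyclopentane rings are bought, ring B is the only ring made.

Key step: step 15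

Assumption: the target is made as drawn, i.e. (3'S,7'S,11'R) in the chain, a cis-(1R,3S)-cyclopentane and a (2R)-6-methylheptan-2-yl group, and (1R,3S)-3-(methoxycarbonyl)cyclopentane-1-carboxylic acid is taken as a purchasable single enantiomer.

**Route**

Step 1
Reactants: 1 (2E,6E)-farnesol
Product: 2 tert-butyl(diphenyl)silyl ether of (2E,6E)-farnesol
Conditions: TBDPSCl, imidazole, CH2Cl2, rt
Reagents that add atoms: tert-butyl(chloro)diphenylsilane CC(C)(C)[Si](Cl)(c1ccccc1)c1ccccc1
Why: Standard silylation of a primary allylic alcohol; the robust silyl ether survives the selenium oxidation, the ylide chemistry and the hydrogenation.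

Step 2
Reactants: 2 farnesyl silyl ether
Product: 3 (2E,6E,10E)-12-[tert-butyl(diphenyl)silyl]oxy-2,6,10-trimethyldodeca-2,6,10-trien-1-ol
Conditions: SeO2 (0.3 equiv), t-BuOOH, salicylic acid (0.1 equiv), CH2Cl2, 0 °C to rt
Reagents that add atoms: tert-butyl hydroperoxide CC(C)(C)OO; selenium dioxide (catalytic oxygen carrier) O=[Se]=O
Why: Catalytic SeO2 allylic oxidation (ene reaction, then [2,3]-sigmatropic shift) should attack the electron-rich terminal trisubstituted alkene at its E-methyl group and give the (E)-allylic alcohol, which fixes the C10'=C11' geometry needed in step 10.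

Step 3
Reactants: 3 allylic alcohol
Product: 4 [(2E,6E,10E)-12-bromo-3,7,11-trimethyldodeca-2,6,10-trienoxy]-tert-butyl-diphenylsilane
Conditions: CBr4, PPh3, CH2Cl2, 0 °C
Reagents that add atoms: carbon tetrabromide BrC(Br)(Br)Br
Why: Appel bromination of a primary allylic alcohol proceeds by SN2 displacement without allylic transposition or loss of alkene geometry.

Step 4
Reactants: 4 allylic bromide
Product: 5 [(3E,7E,11E)-13-[tert-butyl(diphenyl)silyl]oxy-3,7,11-trimethyltrideca-3,7,11-trienyl]triphenylphosphonium bromide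
Conditions: Ph3PCH3Br, n-BuLi, THF, 0 °C; then 4, −78 °C to rt
Reagents that add atoms: methyltriphenylphosphonium bromide C[P+](c1ccccc1)(c1ccccc1)c1ccccc1.[Br-]
Why: C-alkylation of methylenetriphenylphosphorane by the primary allylic bromide (SN2) gives the one-carbon-homologated phosphonium salt (the new carbon is C13'), which should precipitate from THF and so escape transylidation.

Step 5
Reactants: 6 (1R,3S)-3-(methoxycarbonyl)cyclopentane-1-carboxylic acid
Product: 7 methyl (1S,3R)-3-(hydroxymethyl)cyclopentane-1-carboxylate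
Conditions: BH3·SMe2, THF, 0 °C to rt; aqueous work-up
Reagents that add atoms: none
Why: Borane reduces a carboxylic acid chemoselectively beside a methyl ester; both ring stereocentres come with 6 and are not touched.

Step 6
Reactants: 7 hydroxy ester
Product: 9 [(1R,3S)-3-ethynylcyclopentyl]methanol, via hydroxy aldehyde 8 (not isolated)
Conditions: DIBAL-H (2.2 equiv), CH2Cl2, −78 °C; then MeOH, K2CO3, dimethyl (1-diazo-2-oxopropyl)phosphonate, −78 °C to rt
Reagents that add atoms: dimethyl (1-diazo-2-oxopropyl)phosphonate CC(=O)C(=[N+]=[N-])P(=O)(OC)OC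
Why: One-pot ester half-reduction and Ohira–Bestmann (Seyferth–Gilbert) homologation; the cis hydroxy aldehyde 8 is held as its bridged lactol, which should disfavour epimerisation at the carbon next to the formyl group.

Step 7
Reactants: 9 alkynol
Product: 11 [(1R,3S)-3-[(2E)-6-methylhepta-2,5-dien-2-yl]cyclopentyl]methanol, via alkenylalane 10 (not isolated)
Conditions: Me3Al (3 equiv), Cp2ZrCl2 (0.25 equiv), CH2Cl2, 0 °C to rt; then 1-chloro-3-methylbut-2-ene, Pd(PPh3)4 (5 mol %), THF, rt
Reagents that add atoms: trimethylaluminium C[Al](C)C; 1-chloro-3-methylbut-2-ene CC(C)=CCCl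
Why: Negishi carboalumination adds methyl and aluminium syn across the terminal alkyne (methyl to the internal carbon) and the palladium-catalysed alkenyl–allyl coupling proceeds with retention, giving the (E)-trisubstituted alkene; the hydroxyl is carried as its aluminium alkoxide.

Step 8
Reactants: 11 dienol
Product: 12 (1R,3S)-3-[(2E)-6-methylhepta-2,5-dien-2-yl]cyclopentane-1-carbaldehyde
Conditions: Dess–Martin periodinane, NaHCO3, CH2Cl2, 0 °C
Reagents that add atoms: none
Why: Buffered Dess–Martin oxidation gives the aldehyde under non-basic conditions, so the ring carbon next to the formyl group should not epimerise and the skipped diene should not isomerise.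

Step 9
Reactants: 5 phosphonium bromide; 12 aldehyde
Product: 14 tert-butyl-diphenyl-[(2E,6E,10E,13Z)-3,7,11-trimethyl-14-[(1R,3S)-3-[(2E)-6-methylhepta-2,5-dien-2-yl]cyclopentyl]tetradeca-2,6,10,13-tetraenoxy]silane, via phosphonium ylide 13 (not isolated)
Conditions: NaHMDS, THF, −78 to 0 °C; then 12, −78 °C to rt
Reagents that add atoms: none
Why: Wittig olefination with an unstabilised ylide at low temperature joins the two halves at C13'=C14' (Z expected, geometry irrelevant) faster than the aldehyde can enolise.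

Step 10
Reactants: 14 hexaene
Product: 15 tert-butyl-diphenyl-[(3S,7S,11R)-3,7,11-trimethyl-14-[(1R,3S)-3-[(2R)-6-methylheptan-2-yl]cyclopentyl]tetradecoxy]silane
Conditions: H2 (50 bar), [Ir(cod)(L*)][B(C6H3-3,5-(CF3)2)4] (4 mol %), CH2Cl2, rt; L* = the antipode of an enantiopure 2-aryl-8-(di-tert-butylphosphinooxy)-5,6,7,8-tetrahydroquinoline (pyridine–phosphinite) that gives (3S,7S)-3,7,11-trimethyldodecan-1-ol from (2E,6E)-farnesol
Reagents that add atoms: none
Why: Iridium-catalysed asymmetric hydrogenation of unfunctionalised trisubstituted alkenes with a chiral N,P ligand: the four E-trisubstituted alkenes (C2'=C3', C6'=C7', C10'=C11' and C2=C3 of the heptadienyl group) present the same substitution pattern, so one ligand antipode should add hydrogen to the same relative face of each and set C3' (S), C7' (S), C11' (R) and the heptanyl C2 (R) by catalyst control, while the Z-disubstituted and isopropylidene alkenes are reduced without creating stereocentres and the ring centres are kept.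

Step 11
Reactants: 15 saturated silyl ether
Product: 16 (3S,7S,11R)-3,7,11-trimethyl-14-[(1R,3S)-3-[(2R)-6-methylheptan-2-yl]cyclopentyl]tetradecan-1-ol
Conditions: TBAF, THF, rt
Reagents that add atoms: none
Why: Fluoride-mediated desilylation of a primary silyl ether; nothing else in the molecule is reactive.

Step 12
Reactants: 16 alcohol
Product: 17 (3S,7S,11R)-1-iodo-3,7,11-trimethyl-14-[(1R,3S)-3-[(2R)-6-methylheptan-2-yl]cyclopentyl]tetradecane
Conditions: I2, PPh3, imidazole, CH2Cl2, 0 °C to rt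
Reagents that add atoms: iodine II
Why: Appel-type iodination of an unhindered primary alcohol by SN2 displacement of the oxyphosphonium group.

Step 13
Reactants: 17 iodide
Product: 18 (5S,9S,13R)-1-ethoxy-5,9,13-trimethyl-16-[(1R,3S)-3-[(2R)-6-methylheptan-2-yl]cyclopentyl]hexadec-1-yne
Conditions: ethoxyacetylene, n-BuLi, THF, −78 °C; then 17, HMPA, −78 °C to rt
Reagents that add atoms: ethoxyacetylene CCOC#C
Why: SN2 alkylation of lithium ethoxyacetylide by a primary iodide in the presence of HMPA, a known route to 1-alkoxy-1-alkynes.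

Step 14
Reactants: 19 racemic 2-methoxy-2-phenylacetic acid
Product: 20 racemic 1-methoxy-1-phenylpropan-2-one
Conditions: MeLi (2.2 equiv), THF/Et2O, 0 °C to rt; then H2O
Reagents that add atoms: methyllithium [Li]C
Why: Addition of methyllithium to the lithium carboxylate gives a dilithio ketone hydrate that collapses to the methyl ketone only on work-up; the stereocentre is racemic and is destroyed in step 15.

Step 15
Reactants: 18 ynol ether; 20 1-methoxy-1-phenylpropan-2-one
Product: 22 1-ethoxy-4-methoxy-3-methyl-2-[(3S,7S,11R)-3,7,11-trimethyl-14-[(1R,3S)-3-[(2R)-6-methylheptan-2-yl]cyclopentyl]tetradecyl]naphthalene, via dihydronaphthalenol 21 (not isolated)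
Conditions: 20 (1.5 equiv), TiCl4 (1.2 equiv), CH2Cl2, −78 °C; slow addition of 18; −78 to 0 °C; aq NaHCO3
Reagents that add atoms: none
Why: Proposed new method: TiCl4 chelates the methoxy and carbonyl oxygens of 20, the nucleophilic chain-bearing carbon of ynol ether 18 adds to the ketone carbon (future C2–C3 bond of ring B), and the resulting ethoxy-ketenium carbon is captured by the ortho carbon of the phenyl ring (future C1–C8a bond), after which loss of water from 21 aromatises ring B. The closest known reactions are the Lewis-acid benzannulation of arylacetaldehydes and α-aryl ketones with alkynes and the arene capture of ketenium ions generated from ynol ethers; new here is an ynol ether as the alkyne partner of a ketone. Ring B closes by a six-membered Friedel–Crafts attack on the sp ketenium carbon (6-exo with respect to the C=O+ bond), following the intermolecular C–C bond formation. The two stereocentres of 21 are transient and vanish on aromatisation, and the side-chain centres are remote and untouched. Regiochemistry is fixed by the polarisation of the ynol ether and by the ortho tether; the chemoselectivity needed is arene capture in preference to the known oxete closure and ester formation, which the poorly nucleophilic chelated titanium alkoxide, the strain of the four-membered ring and the irreversible aromatisation should favour.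

Step 16
Reactants: 22 dialkoxynaphthalene
Product: 23 2-methyl-3-[(3S,7S,11R)-3,7,11-trimethyl-14-[(1R,3S)-3-[(2R)-6-methylheptan-2-yl]cyclopentyl]tetradecyl]naphthalene-1,4-dione
Conditions: (NH4)2Ce(NO3)6 (2.5 equiv), MeCN/CH2Cl2/H2O, 0 °C
Reagents that add atoms: water O
Why: Oxidative dealkylation of a 1,4-dialkoxynaphthalene by tetravalent cerium (arene radical cation, water addition, loss of the two alcohols) gives the 1,4-quinone; the saturated chain is inert.

**Compound list**

1 | (2E,6E)-3,7,11-trimethyldodeca-2,6,10-trien-1-ol ((2E,6E)-farnesol) | OC/C=C(C)/CC/C=C(C)/CCC=C(C)C | starting material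
2 | tert-butyl-diphenyl-[(2E,6E)-3,7,11-trimethyldodeca-2,6,10-trienoxy]silane | CC(C)(C)[Si](OC/C=C(C)/CC/C=C(C)/CCC=C(C)C)(c1ccccc1)c1ccccc1 | intermediate
3 | (2E,6E,10E)-12-[tert-butyl(diphenyl)silyl]oxy-2,6,10-trimethyldodeca-2,6,10-trien-1-ol | CC(C)(C)[Si](OC/C=C(C)/CC/C=C(C)/CC/C=C(C)/CO)(c1ccccc1)c1ccccc1 | intermediate
4 | [(2E,6E,10E)-12-bromo-3,7,11-trimethyldodeca-2,6,10-trienoxy]-tert-butyl-diphenylsilane | CC(C)(C)[Si](OC/C=C(C)/CC/C=C(C)/CC/C=C(C)/CBr)(c1ccccc1)c1ccccc1 | intermediate
5 | [(3E,7E,11E)-13-[tert-butyl(diphenyl)silyl]oxy-3,7,11-trimethyltrideca-3,7,11-trienyl]triphenylphosphonium bromide | CC(C)(C)[Si](OC/C=C(C)/CC/C=C(C)/CC/C=C(C)/CC[P+](c1ccccc1)(c1ccccc1)c1ccccc1)(c1ccccc1)c1ccccc1.[Br-] | intermediate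
6 | (1R,3S)-3-(methoxycarbonyl)cyclopentane-1-carboxylic acid (cis) | OC(=O)[C@@H]1CC[C@H](C(=O)OC)C1 | starting material
7 | methyl (1S,3R)-3-(hydroxymethyl)cyclopentane-1-carboxylate | OC[C@@H]1CC[C@H](C(=O)OC)C1 | intermediate
8 | (1S,3R)-3-(hydroxymethyl)cyclopentane-1-carbaldehyde (in equilibrium with its bridged lactol) | OC[C@@H]1CC[C@H](C=O)C1 | intermediate
9 | [(1R,3S)-3-ethynylcyclopentyl]methanol | OC[C@@H]1CC[C@H](C#C)C1 | intermediate
10 | (E)-alkenyl(dimethyl)alane of 9 with the hydroxyl as its dimethylaluminium alkoxide | C[Al](C)OC[C@@H]1CC[C@H](/C(C)=C/[Al](C)C)C1 | intermediate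
11 | [(1R,3S)-3-[(2E)-6-methylhepta-2,5-dien-2-yl]cyclopentyl]methanol | OC[C@@H]1CC[C@H](/C(C)=C/CC=C(C)C)C1 | intermediate
12 | (1R,3S)-3-[(2E)-6-methylhepta-2,5-dien-2-yl]cyclopentane-1-carbaldehyde | O=C[C@@H]1CC[C@H](/C(C)=C/CC=C(C)C)C1 | intermediate
13 | triphenylphosphonium ylide derived from 5 | CC(C)(C)[Si](OC/C=C(C)/CC/C=C(C)/CC/C=C(C)/CC=P(c1ccccc1)(c1ccccc1)c1ccccc1)(c1ccccc1)c1ccccc1 | intermediate
14 | tert-butyl-diphenyl-[(2E,6E,10E,13Z)-3,7,11-trimethyl-14-[(1R,3S)-3-[(2E)-6-methylhepta-2,5-dien-2-yl]cyclopentyl]tetradeca-2,6,10,13-tetraenoxy]silane | CC(C)(C)[Si](OC/C=C(C)/CC/C=C(C)/CC/C=C(C)/C/C=C\[C@@H]1CC[C@H](/C(C)=C/CC=C(C)C)C1)(c1ccccc1)c1ccccc1 | intermediate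
15 | tert-butyl-diphenyl-[(3S,7S,11R)-3,7,11-trimethyl-14-[(1R,3S)-3-[(2R)-6-methylheptan-2-yl]cyclopentyl]tetradecoxy]silane | CC(C)(C)[Si](OCC[C@@H](C)CCC[C@@H](C)CCC[C@@H](C)CCC[C@@H]1CC[C@H]([C@H](C)CCCC(C)C)C1)(c1ccccc1)c1ccccc1 | intermediate
16 | (3S,7S,11R)-3,7,11-trimethyl-14-[(1R,3S)-3-[(2R)-6-methylheptan-2-yl]cyclopentyl]tetradecan-1-ol | OCC[C@@H](C)CCC[C@@H](C)CCC[C@@H](C)CCC[C@@H]1CC[C@H]([C@H](C)CCCC(C)C)C1 | intermediate
17 | (3S,7S,11R)-1-iodo-3,7,11-trimethyl-14-[(1R,3S)-3-[(2R)-6-methylheptan-2-yl]cyclopentyl]tetradecane | ICC[C@@H](C)CCC[C@@H](C)CCC[C@@H](C)CCC[C@@H]1CC[C@H]([C@H](C)CCCC(C)C)C1 | intermediate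
18 | (5S,9S,13R)-1-ethoxy-5,9,13-trimethyl-16-[(1R,3S)-3-[(2R)-6-methylheptan-2-yl]cyclopentyl]hexadec-1-yne | CCOC#CCC[C@@H](C)CCC[C@@H](C)CCC[C@@H](C)CCC[C@@H]1CC[C@H]([C@H](C)CCCC(C)C)C1 | intermediate
19 | racemic 2-methoxy-2-phenylacetic acid | COC(C(=O)O)c1ccccc1 | starting material
20 | racemic 1-methoxy-1-phenylpropan-2-one | COC(C(C)=O)c1ccccc1 | intermediate
21 | 4-ethoxy-1-methoxy-2-methyl-3-[(3S,7S,11R)-3,7,11-trimethyl-14-[(1R,3S)-3-[(2R)-6-methylheptan-2-yl]cyclopentyl]tetradecyl]-1,2-dihydronaphthalen-2-ol (titanium alkoxide, diastereomer mixture at C1 and C2) | CCOC1=C(CC[C@@H](C)CCC[C@@H](C)CCC[C@@H](C)CCC[C@@H]2CC[C@H]([C@H](C)CCCC(C)C)C2)C(C)(O)C(OC)c2ccccc12 | intermediate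
22 | 1-ethoxy-4-methoxy-3-methyl-2-[(3S,7S,11R)-3,7,11-trimethyl-14-[(1R,3S)-3-[(2R)-6-methylheptan-2-yl]cyclopentyl]tetradecyl]naphthalene | CCOc1c(CC[C@@H](C)CCC[C@@H](C)CCC[C@@H](C)CCC[C@@H]2CC[C@H]([C@H](C)CCCC(C)C)C2)c(C)c(OC)c2ccccc12 | intermediate
23 | 2-methyl-3-[(3S,7S,11R)-3,7,11-trimethyl-14-[(1R,3S)-3-[(2R)-6-methylheptan-2-yl]cyclopentyl]tetradecyl]naphthalene-1,4-dione | CC1=C(CC[C@@H](C)CCC[C@@H](C)CCC[C@@H](C)CCC[C@@H]2CC[C@H]([C@H](C)CCCC(C)C)C2)C(=O)c2ccccc2C1=O | target

**Step count**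

Total steps: 16. Longest linear sequence: 11 steps (steps 1, 2, 3, 4, 9, 10, 11, 12, 13, 15, 16).

**Steps most likely to fail**

1. Step 15 (Proposed new method). After the first C–C bond is formed, the titanium alkoxide may close onto the ketenium carbon and the oxete may ring-open to the α,β-unsaturated ester (carbonyl–ynol ether metathesis); the ynol ether may also be protonated and hydrated before it meets the ketone. The fallback uses known chemistry, sets out from iodide 17 and returns to the route at target 23. Commercial 1,4-dimethoxy-2-methylnaphthalene is brominated (Br2, CH2Cl2, 0 °C) to 2-bromo-1,4-dimethoxy-3-methylnaphthalene F1. Zinc insertion into 17 (Zn dust, LiCl, THF, 50 °C) gives the alkylzinc iodide F2. Negishi coupling of F2 with F1 (Pd(OAc)2, SPhos, THF, 60 °C) gives 1,4-dimethoxy-2-methyl-3-[(3S,7S,11R)-3,7,11-trimethyl-14-[(1R,3S)-3-[(2R)-6-methylheptan-2-yl]cyclopentyl]tetradecyl]naphthalene F3. Oxidation of F3 with (NH4)2Ce(NO3)6 as in step 16 gives 23.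

2. Step 10. Facial control may be incomplete at one of the four trisubstituted alkenes, and double-bond migration within the skipped dienes (above all from the Z-disubstituted C13'=C14' alkene toward the ring) may erode the C11' centre or epimerise the ring carbon; the resulting diastereomers would not be separable. The fallback sets out from hexaene 14 and returns at 15. Diimide (2-nitrobenzenesulfonylhydrazide, Et3N, CH2Cl2, rt) reduces only the Z-1,2-disubstituted alkene and gives tert-butyl-diphenyl-[(2E,6E,10E)-3,7,11-trimethyl-14-[(1R,3S)-3-[(2E)-6-methylhepta-2,5-dien-2-yl]cyclopentyl]tetradeca-2,6,10-trienoxy]silane F4. F4 no longer holds the migration-prone alkene next to the ring stereocentre and is then hydrogenated with the same iridium catalyst to 15.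

3. Step 13. Substitution of the long-chain primary iodide by the acetylide may be slow and lose out to E2 elimination, and the acid-labile ynol ether may be lost by hydration during isolation. The fallback sets out from 17 and returns at 23 through a silyl ynol ether. Lithium acetylide–ethylenediamine (DMSO, rt) converts 17 into (5S,9S,13R)-5,9,13-trimethyl-16-[(1R,3S)-3-[(2R)-6-methylheptan-2-yl]cyclopentyl]hexadec-1-yne F5. Deprotonation (n-BuLi) and oxidation of the lithium acetylide with lithium tert-butyl peroxide (THF, −78 to 0 °C) give the lithium ynolate F6, which is O-silylated with triisopropylsilyl triflate to the 1-(triisopropylsilyloxy)alkyne F7. F7 takes the place of 18 in step 15 and gives the 1-(triisopropylsilyloxy)-4-methoxynaphthalene F8, which (NH4)2Ce(NO3)6 oxidises to 23.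

**Further compounds**

F1 | step 15 | 2-bromo-1,4-dimethoxy-3-methylnaphthalene | COc1c(Br)c(C)c(OC)c2ccccc12
F2 | step 15 | [(3S,7S,11R)-3,7,11-trimethyl-14-[(1R,3S)-3-[(2R)-6-methylheptan-2-yl]cyclopentyl]tetradecyl]zinc iodide | I[Zn]CC[C@@H](C)CCC[C@@H](C)CCC[C@@H](C)CCC[C@@H]1CC[C@H]([C@H](C)CCCC(C)C)C1
F3 | step 15 | 1,4-dimethoxy-2-methyl-3-[(3S,7S,11R)-3,7,11-trimethyl-14-[(1R,3S)-3-[(2R)-6-methylheptan-2-yl]cyclopentyl]tetradecyl]naphthalene | COc1c(CC[C@@H](C)CCC[C@@H](C)CCC[C@@H](C)CCC[C@@H]2CC[C@H]([C@H](C)CCCC(C)C)C2)c(C)c(OC)c2ccccc12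
F4 | step 10 | tert-butyl-diphenyl-[(2E,6E,10E)-3,7,11-trimethyl-14-[(1R,3S)-3-[(2E)-6-methylhepta-2,5-dien-2-yl]cyclopentyl]tetradeca-2,6,10-trienoxy]silane | CC(C)(C)[Si](OC/C=C(C)/CC/C=C(C)/CC/C=C(C)/CCC[C@@H]1CC[C@H](/C(C)=C/CC=C(C)C)C1)(c1ccccc1)c1ccccc1
F5 | step 13 | (5S,9S,13R)-5,9,13-trimethyl-16-[(1R,3S)-3-[(2R)-6-methylheptan-2-yl]cyclopentyl]hexadec-1-yne | C#CCC[C@@H](C)CCC[C@@H](C)CCC[C@@H](C)CCC[C@@H]1CC[C@H]([C@H](C)CCCC(C)C)C1
F6 | step 13 | lithium ynolate of F5 (lithium (5S,9S,13R)-5,9,13-trimethyl-16-[(1R,3S)-3-[(2R)-6-methylheptan-2-yl]cyclopentyl]hexadec-1-yn-1-olate) | [Li+].[O-]C#CCC[C@@H](C)CCC[C@@H](C)CCC[C@@H](C)CCC[C@@H]1CC[C@H]([C@H](C)CCCC(C)C)C1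
F7 | step 13 | triisopropyl-[(5S,9S,13R)-5,9,13-trimethyl-16-[(1R,3S)-3-[(2R)-6-methylheptan-2-yl]cyclopentyl]hexadec-1-ynoxy]silane | CC(C)[Si](OC#CCC[C@@H](C)CCC[C@@H](C)CCC[C@@H](C)CCC[C@@H]1CC[C@H]([C@H](C)CCCC(C)C)C1)(C(C)C)C(C)C
F8 | step 13 | triisopropyl-[4-methoxy-3-methyl-2-[(3S,7S,11R)-3,7,11-trimethyl-14-[(1R,3S)-3-[(2R)-6-methylheptan-2-yl]cyclopentyl]tetradecyl]naphthalen-1-yl]oxysilane | COc1c(C)c(CC[C@@H](C)CCC[C@@H](C)CCC[C@@H](C)CCC[C@@H]2CC[C@H]([C@H](C)CCCC(C)C)C2)c(O[Si](C(C)C)(C(C)C)C(C)C)c2ccccc12
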